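Numbering and feature: C1 ketone, C2=C3 (C3 carries CH3), cyclobutane C4–C5–C11–C10, C6 (CH3 and C14H2O), C7 carbinol, C8, C9, C10 (CH3). C10 and C11 are the β- and α-carbons of a latent C5 carbonyl inside the seven-membered ring C5–C6–C7–C8–C9–C10–C11, and the four carbons C1–C2=C3(CH3)–C4 that span them are an isoprene unit.
Late stage: target ⇒ diol + two angelic acids; the C1 carbonyl ⇒ allylic oxidation of the C2=C3 alkene; C5–H ⇒ deoxygenation of a C5 cyclobutanol.
Cyclobutane (formed last): C4–C5 ⇒ Norrish–Yang photocyclisation of the C5 ketone onto the allylic C4–H of a cis-fused bicyclo[5.4.0]undecenone.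
Six-membered ring (formed second): C11–C1 and C4–C10 ⇒ Lewis acid Diels–Alder reaction of isoprene with a β-methyl cycloheptenone, the face being chosen by C6.
Seven-membered ring (from the starting material): cycloheptane-1,3-dione ⇒ 2-methyl-2-(oxymethyl) dione, enzymatic desymmetrisation (C6, C7), diol locked as a trans-fused di-tert-butylsilylene, enone by Saegusa / conjugate methylation / Saegusa.

Key step: step 9

Assumption: the Diels–Alder adduct is taken to be crystalline, so that the photocyclisation can be run in the solid state; if it is not, the irradiation is run in degassed benzene.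

Step 1
Reactants: 1 cycloheptane-1,3-dione
Product: 2 2-methylcycloheptane-1,3-dione
Conditions: MeI (1.1 equiv), K2CO3, acetone, rt
Reagents that add atoms: iodomethane, CI
Why: C-alkylation of the 1,3-dione enolate by the soft electrophile MeI is the standard C-methylation of cyclic 1,3-diones, and no stereocentre is formed.

Step 2
Reactants: 2 2-methylcycloheptane-1,3-dione
Product: 3 2-(hydroxymethyl)-2-methylcycloheptane-1,3-dione
Conditions: 37% aq. CH2O, Et3N (cat.), THF, 0 °C → rt
Reagents that add atoms: formaldehyde, C=O
Why: Aldol (Tollens-type) hydroxymethylation at the only acidic carbon builds quaternary C6 with C14 bound through carbon, whereas a chloromethyl ether would alkylate the dione mainly on oxygen; the product keeps a mirror plane, so no stereocentre is set yet.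

Step 3
Reactants: 3 2-(hydroxymethyl)-2-methylcycloheptane-1,3-dione
Product: 4 2-[(tert-butyldimethylsilyloxy)methyl]-2-methylcycloheptane-1,3-dione
Conditions: TBSCl, imidazole, DMF, 0 °C
Reagents that add atoms: tert-butyldimethylsilyl chloride, CC(C)(C)[Si](C)(C)Cl
Why: Silylation of the primary alcohol under near-neutral conditions blocks retro-aldol loss of formaldehyde during the aqueous reduction that follows.

Step 4
Reactants: 4 2-[(tert-butyldimethylsilyloxy)methyl]-2-methylcycloheptane-1,3-dione
Product: 5 (2R,3S)-2-[(tert-butyldimethylsilyloxy)methyl]-3-hydroxy-2-methylcycloheptan-1-one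
Conditions: ketoreductase (chosen by screening), NADP+ (cat.), i-PrOH, KH2PO4/K2HPO4 buffer pH 7, DMSO, 30 °C
Reagents that add atoms: none
Why: Enzymatic desymmetrising reduction of a prochiral 2,2-disubstituted cyclic 1,3-dione, in which the enzyme picks one enantiotopic carbonyl and one of its faces; this sets the carbinol C7 (S) and with it the quaternary C6 (R), hydroxyl cis to the methyl, and an enzyme giving this isomer is taken from a screening panel.

Step 5
Reactants: 5 (2R,3S)-2-[(tert-butyldimethylsilyloxy)methyl]-3-hydroxy-2-methylcycloheptan-1-one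
Product: 6 (2R,3S)-3-hydroxy-2-(hydroxymethyl)-2-methylcycloheptan-1-one
Conditions: HF·pyridine, THF, 0 °C → rt
Reagents that add atoms: none
Why: Fluoride cleavage of the silyl ether under mildly acidic conditions frees the 1,3-diol without exposing the β-hydroxy ketone to base, so no retro-aldol occurs.

Step 6
Reactants: 6 (2R,3S)-3-hydroxy-2-(hydroxymethyl)-2-methylcycloheptan-1-one
Product: 7 (6R,7S) silylene ketone (C5 ketone; C7–O and C14–O bridged by Si(t-Bu)2 in a trans-fused 1,3-dioxa-2-silinane)
Conditions: tBu2Si(OTf)2, 2,6-lutidine, CH2Cl2, 0 °C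
Reagents that add atoms: di-tert-butylsilyl bis(trifluoromethanesulfonate), CC(C)(C)[Si](OS(=O)(=O)C(F)(F)F)(OS(=O)(=O)C(F)(F)F)C(C)(C)C
Why: Silylene formation across the 1,3-diol gives a six-membered ring that is trans-fused (both C–O bonds equatorial), which ties C14 back into the ring plane and leaves the C6 methyl axial as the later facial control element.

Step 7
Reactants: 7 (6R,7S) silylene ketone
Product: 9 (6R,7S) silylene cyclohept-2-enone (C5 ketone with C10=C11), via silyl enol ether 8 (not isolated)
Conditions: LiN(SiMe3)2, TMSCl, THF, −78 °C; then Pd(OAc)2, MeCN, rt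
Reagents that add atoms: chlorotrimethylsilane, C[Si](C)(C)Cl (its atoms stay in 8 only)
Why: Saegusa–Ito dehydrogenation; because C6 is quaternary the ketone can enolise only towards C11, so the enone is formed without regiochemical ambiguity.

Step 8
Reactants: 9 (6R,7S) silylene cyclohept-2-enone
Product: 11 (6R,7S) β-methyl enone (C5 ketone with C10=C11 and CH3 on C10), via silyl enol ether 10 (not isolated)
Conditions: MeMgBr, CuBr·SMe2 (cat.), TMSCl, THF, −78 °C; then Pd(OAc)2, MeCN, rt
Reagents that add atoms: methylmagnesium bromide, C[Mg]Br; chlorotrimethylsilane, C[Si](C)(C)Cl (its atoms stay in 10 only)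
Why: Copper-catalysed conjugate methylation with silyl trapping followed by a second Saegusa–Ito dehydrogenation (β-hydride loss from C10–H) reinstates the enone with the methyl on C10; the transient C10 stereocentre is destroyed again, so its configuration does not matter.

Step 9
Reactants: 11 (6R,7S) β-methyl enone; 12 isoprene
Product: 13 (6R,7S,10R,11S) cis-fused bicyclo[5.4.0]undecenone (C5 ketone; C2=C3 alkene with CH3 on C3; angular CH3 on C10 and H on C11 cis to each other)
Conditions: isoprene (10 equiv), AlBr3/AlMe3 (10:1), toluene–CH2Cl2, −10 → 0 °C, cold Et3N quench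
Reagents that add atoms: none
Why: AlBr3 (kept proton-free by AlMe3) binds the C5 carbonyl oxygen and lowers the enone LUMO, so that isoprene adds across C10=C11 in a concerted but asynchronous normal-demand [4+2] cycloaddition in which the bond to the β-carbon C10 runs ahead. The closest known reaction type is the Lewis acid-promoted Diels–Alder reaction of 3-methylcycloalk-2-enones with isoprene and other 2-substituted butadienes, for which this mixed aluminium promoter is used when the enone is β,β-disubstituted. The six-membered ring C11–C1–C2–C3–C4–C10 closes by cycloaddition, both σ-bonds (C11–C1 and C4–C10) being formed suprafacially on one face of the enone, which makes the ring fusion cis. C10 and C11 are the two new stereocentres: their relative configuration follows from the suprafacial addition, and their absolute configuration is controlled by C6, whose methyl group stands axial on the silylene-locked seven-membered ring and screens its own face, so that the diene adds anti to it. The step needs para regioselectivity, which comes from the larger HOMO coefficient at the isoprene CH2 next to the methyl-bearing carbon (the future C4) pairing with the β-carbon C10, and it needs C11–H to stay cis, which the cold basic quench secures before the adduct can enolise.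

Step 10
Reactants: 13 (6R,7S,10R,11S) cis-fused bicyclo[5.4.0]undecenone
Product: 14 tricyclic cyclobutanol (C4–C5 bond closed; tertiary OH on C5 on the side of the C1–C2=C3 bridge)
Conditions: hν (medium-pressure Hg lamp, Pyrex filter), crystalline 13 suspended in aqueous sodium dodecyl sulfate, rt
Reagents that add atoms: none
Why: Norrish–Yang photocyclisation: n→π* excitation of the C5 ketone is followed by 1,5-hydrogen transfer of the pseudo-axial allylic C4–H through a six-membered transition state (C5 sits axial on the cis-fused cyclohexene, 1,3 to that hydrogen) and collapse of the ketyl/allyl 1,4-biradical at C4; the two centres can only be joined on the cyclohexene face that already carries C5, so C4 and C5 are fixed by the cis fusion, and the crystal lattice is used to hold back α-cleavage at C5–C6.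

Step 11
Reactants: 14 tricyclic cyclobutanol
Product: 15 methyl oxalate of the C5 cyclobutanol
Conditions: ClC(O)CO2Me, Et3N, DMAP (cat.), CH2Cl2, 0 °C → rt
Reagents that add atoms: methyl chlorooxalate, COC(=O)C(Cl)=O
Why: Acylation with the small, very reactive oxalyl chloride half-ester reaches the hindered tertiary alcohol under amine conditions, which avoids the metal alkoxide that could reopen the 2-vinylcyclobutanol.

Step 12
Reactants: 15 methyl oxalate of the C5 cyclobutanol
Product: 16 tricyclic alkene (C5–H; C2=C3 alkene; silylene intact; stereocentres as in the target)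
Conditions: Bu3SnH, AIBN, toluene, 110 °C
Reagents that add atoms: none
Why: Barton–McCombie-type radical chain deoxygenation of a tertiary methyl oxalate: the stannyl radical adds to the oxalate, C5–O cleaves to the tertiary cyclobutyl radical (no elimination pathway exists at the bridgeheads), and hydrogen transfer from Bu3SnH can only occur on the side left free by the C6–C9 bridge, which fixes C5.

Step 13
Reactants: 16 tricyclic alkene
Product: 17 tricyclic enone (C1 ketone conjugated with C2=C3; silylene intact)
Conditions: CrO3, 3,5-dimethylpyrazole, CH2Cl2, −20 °C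
Reagents that add atoms: chromium trioxide, O=[Cr](=O)=O
Why: Allylic oxidation of a pinene-type alkene to the verbenone-type enone: C1 is the only allylic CH2 (C4 is a bridgehead and the C3 methyl is less readily oxidised by this reagent), and no stereocentre is touched.

Step 14
Reactants: 17 tricyclic enone
Product: 18 enone diol (free C7–OH and C14–OH)
Conditions: HF·pyridine, THF, 0 °C → rt
Reagents that add atoms: none
Why: Fluoride cleaves both Si–O bonds of the silylene; the enone and the cyclobutane are inert to these conditions.

Step 15
Reactants: 18 enone diol; 19 angelic acid ((Z)-2-methylbut-2-enoic acid)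
Product: 21 target diangelate, via mixed anhydride 20 (not isolated)
Conditions: 19 (excess), 2,4,6-trichlorobenzoyl chloride, Et3N, toluene, rt; then 18, 80 °C
Reagents that add atoms: 2,4,6-trichlorobenzoyl chloride, O=C(Cl)c1c(Cl)cc(Cl)cc1Cl (its atoms stay in 20 only)
Why: Yamaguchi-type mixed-anhydride esterification run without a nucleophilic catalyst acylates the primary and the hindered secondary hydroxyl while keeping the (Z)-geometry of the angelate, since no reversible conjugate addition to the acyl donor takes place.

Compound list
1 | cycloheptane-1,3-dione | O=C1CCCCC(=O)C1 | starting material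
2 | 2-methylcycloheptane-1,3-dione | CC1C(=O)CCCCC1=O | intermediate
3 | 2-(hydroxymethyl)-2-methylcycloheptane-1,3-dione | CC1(CO)C(=O)CCCCC1=O | intermediate
4 | 2-[(tert-butyldimethylsilyloxy)methyl]-2-methylcycloheptane-1,3-dione | CC1(CO[Si](C)(C)C(C)(C)C)C(=O)CCCCC1=O | intermediate
5 | (2R,3S)-2-[(tert-butyldimethylsilyloxy)methyl]-3-hydroxy-2-methylcycloheptan-1-one (OH cis to CH3) | CC(C)(C)[Si](C)(C)OC[C@@]1(C)C(=O)CCCC[C@@H]1O | intermediate
6 | (2R,3S)-3-hydroxy-2-(hydroxymethyl)-2-methylcycloheptan-1-one | OC[C@@]1(C)C(=O)CCCC[C@@H]1O | intermediate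
7 | (6R,7S) silylene ketone: diol 6 as trans-fused di-tert-butylsilylene, C5 ketone | CC(C)(C)[Si]1(OC[C@@]2(C)C(=O)CCCC[C@@H]2O1)C(C)(C)C | intermediate
8 | trimethylsilyl enol ether of 7 (C5–OSiMe3, C5=C11) | CC(C)(C)[Si]1(OC[C@@]2(C)C(O[Si](C)(C)C)=CCCC[C@@H]2O1)C(C)(C)C | intermediate
9 | (6R,7S) silylene cyclohept-2-enone (C5 ketone, C10=C11) | CC(C)(C)[Si]1(OC[C@@]2(C)C(=O)C=CCC[C@@H]2O1)C(C)(C)C | intermediate
10 | trimethylsilyl enol ether of the 10-methyl ketone (C5=C11; C10 epimers) | CC(C)(C)[Si]1(OC[C@@]2(C)C(O[Si](C)(C)C)=CC(C)CC[C@@H]2O1)C(C)(C)C | intermediate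
11 | (6R,7S) β-methyl enone (C5 ketone, C10=C11, CH3 on C10, trans-fused silylene) | CC(C)(C)[Si]1(OC[C@@]2(C)C(=O)C=C(C)CC[C@@H]2O1)C(C)(C)C | intermediate
12 | isoprene (2-methylbuta-1,3-diene) | C=CC(C)=C | starting material
13 | (6R,7S,10R,11S) cis-fused bicyclo[5.4.0]undecenone (C5 ketone, C2=C3 with CH3 on C3, C10–CH3 and C11–H cis, six-membered ring anti to the C6 methyl) | CC(C)(C)[Si]1(OC[C@@]2(C)C(=O)[C@H]3CC=C(C)C[C@@]3(C)CC[C@@H]2O1)C(C)(C)C | intermediate
14 | tricyclic cyclobutanol (C4–C5 bond, tertiary C5–OH, C2=C3 alkene, silylene) | CC(C)(C)[Si]1(OC[C@@]2(C)[C@]3(O)[C@H]4CC=C(C)[C@@H]3[C@@]4(C)CC[C@@H]2O1)C(C)(C)C | intermediate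
15 | methyl oxalate of cyclobutanol 14 | CC(C)(C)[Si]1(OC[C@@]2(C)[C@]3(OC(=O)C(=O)OC)[C@H]4CC=C(C)[C@@H]3[C@@]4(C)CC[C@@H]2O1)C(C)(C)C | intermediate
16 | tricyclic alkene (C5–H, C2=C3, silylene; stereocentres as in 21) | CC(C)(C)[Si]1(OC[C@@]2(C)[C@@H]3[C@H]4CC=C(C)[C@@H]3[C@@]4(C)CC[C@@H]2O1)C(C)(C)C | intermediate
17 | (4R,5S,6R,7S,10R,11R) tricyclic enone (C1 ketone, C2=C3, silylene) | CC(C)(C)[Si]1(OC[C@@]2(C)[C@@H]3[C@H]4C(=O)C=C(C)[C@@H]3[C@@]4(C)CC[C@@H]2O1)C(C)(C)C | intermediate
18 | (4R,5S,6R,7S,10R,11R) enone diol (C7–OH, C14–OH) | OC[C@@]1(C)[C@@H]2[C@H]3C(=O)C=C(C)[C@@H]2[C@@]3(C)CC[C@@H]1O | intermediate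
19 | angelic acid, (Z)-2-methylbut-2-enoic acid | C/C=C(/C)C(=O)O | starting material
20 | angelic 2,4,6-trichlorobenzoic anhydride | C/C=C(/C)C(=O)OC(=O)c1c(Cl)cc(Cl)cc1Cl | intermediate
21 | CNP0240716.1, (4R,5S,6R,7S,10R,11R) 7,14-diangelate of the enone diol | C/C=C(/C)C(=O)OC[C@@]1(C)[C@@H]2[C@H]3C(=O)C=C(C)[C@@H]2[C@@]3(C)CC[C@@H]1OC(=O)/C(C)=C\C | target

Total step count: 15. Longest linear sequence: 15 steps, from cycloheptane-1,3-dione (isoprene and angelic acid enter in steps 9 and 15).

Steps most likely to fail

Step 9 (Diels–Alder). The β,β-disubstituted enone with a quaternary α'-carbon may react too slowly, so that cationic oligomerisation of isoprene, attack of the aluminium halide on the silylene, loss of facial or para selectivity, or Lewis acid epimerisation at C11 to the trans-fused ketone takes over. Fallback: the same two bonds are made stepwise and the ring is closed at C2=C3 instead. Setting out from 11, Hosomi–Sakurai conjugate addition of methallyltrimethylsilane (TiCl4, CH2Cl2, −78 °C), anti to the axial C6 methyl, would give the 10-methallyl ketone F1. Allylation at C11, the only enolisable position (LiN(SiMe3)2, allyl bromide, THF, −78 °C), would give the diene ketone F2. Ring-closing metathesis (second-generation Grubbs catalyst, CH2Cl2, 40 °C) then forms the trisubstituted C2=C3 alkene and comes back to the route at 13; if the C11 epimer forms, it is equilibrated with mild base and separated.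

Step 10 (Norrish–Yang). γ-Hydrogen abstraction may be outrun by α-cleavage of the C5–C6 bond next to the quaternary carbon. Oxetane formation between the C5 carbonyl and the C2=C3 alkene may intervene. The allyl radical may collapse at C2 instead of C4, and the biradical may fragment at C10–C11. Fallback: a reductive, non-photochemical closure of the same bond. Setting out from 13, allylic hydroxylation with SeO2 (cat.) and t-BuOOH in CH2Cl2 at the ring CH2 on the more substituted alkene carbon would give the C4 allylic alcohol F3. PPh3/CBr4 would convert it into the C4 allylic bromide F4; an allylic isomer formed alongside leads to the same allyl–samarium species. SmI2 (THF, −78 °C, t-BuOH quench) would then effect an intramolecular Barbier-type allylation of the C5 ketone through the carbon next to C10, which comes back to the route at 14.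

Step 12 (deoxygenation). Hydrogen transfer to the tertiary cyclobutyl radical has to occur under the C1–C3 bridge and may be slow enough for β-scission of a cyclobutane bond or for simple loss of the oxalate to compete. Fallback: a two-electron reductive C–O cleavage in place of the radical chain. Setting out from 14, deprotonation with MeLi at −78 °C and phosphorylation with ClP(O)(NMe2)2 (THF, −78 → 0 °C) would give the C5 tetramethylphosphorodiamidate F5. Dissolving-metal reduction (Li, EtNH2, t-BuOH, THF, 0 °C) then cleaves the C5–O bond with protonation on the only open side and comes back to the route at 16.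

Further compounds
F1 | step 9 | 10-methallyl silylene ketone (C10 quaternary: CH3 and CH2C(CH3)=CH2; C11H2) | CC(C)(C)[Si]1(OC[C@@]2(C)C(=O)C[C@@](C)(CC(C)=C)CC[C@@H]2O1)C(C)(C)C
F2 | step 9 | 11-allyl-10-methallyl silylene ketone (allyl on C11 cis to the methallyl group) | CC(C)(C)[Si]1(OC[C@@]2(C)C(=O)[C@@H](CC=C)[C@@](C)(CC(C)=C)CC[C@@H]2O1)C(C)(C)C
F3 | step 10 | C4 allylic alcohol of the bicyclic ketone 13 (either C4 epimer) | CC(C)(C)[Si]1(OC[C@@]2(C)C(=O)[C@H]3CC=C(C)C(O)[C@@]3(C)CC[C@@H]2O1)C(C)(C)C
F4 | step 10 | C4 allylic bromide of the bicyclic ketone 13 (either C4 epimer) | CC(C)(C)[Si]1(OC[C@@]2(C)C(=O)[C@H]3CC=C(C)C(Br)[C@@]3(C)CC[C@@H]2O1)C(C)(C)C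
F5 | step 12 | C5 N,N,N',N'-tetramethylphosphorodiamidate of cyclobutanol 14 | CC(C)(C)[Si]1(OC[C@@]2(C)[C@]3(OP(=O)(N(C)C)N(C)C)[C@H]4CC=C(C)[C@@H]3[C@@]4(C)CC[C@@H]2O1)C(C)(C)C
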